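The ash run was charged with 4.29 times the starting material of the larch run, yet at 12.0 h the two readings stand at 31% and 28% of the charge, so what you can carry from these runs is a fraction of the charge rather than an amount.

| flask | starting material | partner | free catalyst | second catalyst | remark | time |
|---|---|---|---|---|---|---|
| larch | 0.49 M | 1.2 M | 1 mM | 15 mM | run made earlier |  |
| ash | 2.1 M | 1.2 M | 1 mM | 15 mM | run made earlier |  |
| Monday's | 0.40 M | 1.20 M | 1.0 mM | 15 mM |  | 30 h |
| Thursday's | 0.80 M | 1.20 M | 1.0 mM | 15 mM |  | 30 h |
| Sunday's | 1.5 M | 1.20 M | 1.0 mM | 15 mM |  | 30 h |

- larch (time / h: target / %): 4.00: 9; 8.00: 18; 12.0: 31; 15.0: 34; 20.0: 48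
- ash (time / h: target / %): 4.00: 7; 8.00: 18; 12.0: 28; 15.0: 37; 20.0: 41

(readings scatter by 1.5 percentage points)

- [target] (only what is free in solution) at the end for Monday's, Thursday's, Sunday's, in this order
- how the row runs (hardly changes / falls, then rises / falls all the way / rises, then falls / rises all the way)

- the numbers in the tables scatter with a standard deviation of 1.5 percentage points
- a reading or a percentage of target counts all its forms, free or not
- the concentration of target that is asked is that of its free form alone
- "hardly changes" means that all values lie within two and a half points (for a concentration: within two and a half percent of the largest)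

My own reckoning leans on the larch run, because by 20.0 h it has spent 0.235 M of partner, less than the 0.861 M spent in the ash run. Its last reading gives 0.0327 h⁻¹, which I call the clearing constant: the natural logarithm of the charge over what has not yet become target, divided by the time, a pseudo-first-order constant read from readings that carry their scatter. Carried over 30 h, it reckons 62.5% of each of the three charges as target, which gives 0.250 M, 0.500 M and 0.938 M, and the last of these stays below the 1.20 M of partner charged. These figures count target free or not, as the readings do.

The forecast gives 0.24 M, 0.47 M and 0.76 M, a row that rises all the way, and says “rises all the way, though it is partner-limited at the top”; for Sunday's flask it stands lower than my figure.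

The flasks hold 0.247 M, 0.493 M and 0.643 M of free target, and the row rises all the way.

    starting material + free catalyst ⇌ free catalyst + open intermediate (K = 1.40, k = 820 L mol⁻¹ h⁻¹)
    2 free catalyst ⇌ resting dimer, settled at all times (K = 1600 L mol⁻¹)
    second catalyst + open intermediate ⇌ catalyst intermediate (K = 0.170 L mol⁻¹, k = 4.20 L mol⁻¹ h⁻¹)
    partner + catalyst intermediate → second catalyst + target (k = 690 L mol⁻¹ h⁻¹)
    crystals ⇌ target, rate k5*(cs5 - [target]) while solid is left; crystals form when [target] > cs5 (solubility = 0.620 M, k = 0.830 h⁻¹)

In Monday's flask, with 42.4% of the catalyst free at the end, the forward opening of starting material alone has a half-life of 1.99 h, shorter than the 11 h of open intermediate on second catalyst at that time, and 61.8% of the charge is target there, against the 62.5% that the clearing constant of 0.0327 h⁻¹ gives. Thursday's flask also stands at 61.6%, and Sunday's at 60.7%, or 0.911 M against the reckoned 0.938 M, but 0.268 M of that target lies as crystals, leaving 0.643 M free.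

The data are calculated with made-up constants.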